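All runs come from a simulation with constants of no real substance; noise was put on by code.

The ratio of protic impurity to first end groups charged is 0.500 in the three new flasks, and I build the flask up one process at a time to see what that ratio and the others do to the links.

| flask | first end groups | second end groups | one-sided end groups | protic impurity | remark | time |
|---|---|---|---|---|---|---|
| Tuesday's | 0.064 M | 1.02 equiv | 0.64 mM | 0.032 M | run made earlier |  |
| Wednesday's | 0.043 M | 1.02 equiv | 0.64 mM | 0.032 M | run made earlier |  |
| Sunday's | 0.096 M | 1.02 equiv | 0.64 mM | 0.032 M | run made earlier |  |
| Monday's | 0.064 M | 0.51 equiv | 0.64 mM | 0.032 M | run made earlier |  |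
| beta | 0.064 M | 1.02 equiv (fed, over 3.0 min) | 0.640 mM | 0.0320 M | all else is in the flask from the start; the feed brings no volume worth counting | 15 min |
| epsilon | 0.064 M | 1.02 equiv | 0.640 mM | 0.0320 M | everything together at the start | 15 min |
| alpha | 0.064 M (fed, over 3.0 min) | 1.02 equiv | 0.640 mM | 0.0320 M | all else is in the flask from the start; the feed brings no volume worth counting | 15 min |

- Tuesday's (time / min: links / %, first end groups / %): 1.00: 37.9, 13.2; 3.00: 46.2, 3.2; 6.00: 47.2, 0.8; 10.0: 47.9, 0.7
- Wednesday's (time / min: links / %, first end groups / %): 2.50: 41.3, 7.6; 5.00: 43.9, 2.8; 6.00: 44.1, 2.8; 10.0: 45.4, 0.9
- Sunday's (time / min: links / %, first end groups / %): 1.00: 42.7, 7.1; 3.00: 48.1, 1.1; 6.00: 49.4, 0.3; 10.0: 49.7, 0.2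
- Monday's (time / min: links / %, first end groups / %): 2.50: 25.4, 7.9; 5.00: 28.1, 3.9; 6.00: 28.1, 3.2; 10.0: 27.9, 1.5

(readings scatter by 0.3 percentage points)



1. which flask leads in amount of links, in percent of the first end groups charged ("all alike" within 1.5 percentage points) (beta / epsilon / alpha / all alike)
2. how much links is there at the end, in percent of the first end groups charged: beta
3. how much links is there at the end, in percent of the first end groups charged: epsilon
4. how much links is there at the end, in percent of the first end groups charged: alpha

With the main step alone, first end groups and second end groups give links, and at 1.02 equiv the second end groups cover the charge, so links stand at 100%. If each one-sided end group takes one first end group, that costs 1.00%. If each impurity molecule also spends one second end group, Tuesday's run keeps 52.0% and Wednesday's keeps 27.6%. But Wednesday's reading is 45.4%, more than that, so in that run the impurity has not taken its full count by 10.0 min. Sunday's run loses 0.0481 M of first end groups without making links, more than its 0.032 M of impurity, so a further route spends them.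

Monday's run, with second end groups as the limiting reagent, reads 0.547. This is the link return: links, as a fraction of the first end groups charged, per equivalent of second end groups charged. Its symmetric zero is 0.5, even odds for each second end group. Tuesday's run reads 0.470.

My own reckoning takes epsilon as a repeat of Tuesday's run, near 47.9%. For alpha I use Monday's return, which gives 55.8%. For beta, the second end groups let in over the 3.0 min feed average 0.510 before any of them react, about Monday's 0.51 equiv, so as a rough estimate I put beta near or under Monday's 27.9%.

The forecast also puts alpha first, with 62% there, 48% for epsilon and 28% for beta, and its ground is: “Feeding first end groups keeps them dilute against excess partner”. My figure for alpha is lower, and for beta I stay near the forecast's.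

The flasks end with alpha ahead at 53.4%, epsilon at 48.2% and beta at 20.9%.

    first end groups + second end groups → links (k = 0.400 /M/s)
    first end groups + one-sided end groups → capped ends (k = 110 /M/s)
    second end groups + protic impurity → quenched reagent (k = 0.160 /M/s)
    2 first end groups → self-condensation product (k = 0.390 /M/s)

Beta already holds 77.9% of its first end groups as self-condensation product at 3.00 min, against 44.8% for alpha at 15.0 min. Alpha's link return is 0.524. The neighbour of alpha charged with 0.410 equiv of second end groups reckons, at Monday's return, to 22.4%, and that neighbour ends at 21.1% links.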